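The route rests on cutting the biaryl axis C3'–C8'', which links ring B of the 4',5'-dimethoxyflavone unit to ring A of the apigenin unit. This mirrors the presumed biosynthetic union of two flavone monomers. One Suzuki–Miyaura coupling joins two complete, perbenzylated flavones, so only hydrogenolysis follows. The step exploits two features. C8'', flanked by O1'' and the 7''-oxygen, is the innate site of electrophilic iodination of a 5,7-dialkoxyflavone. C3', ortho to the 4'-methoxy group, already carries a halogen in commercial 5-bromoveratraldehyde. The precursors are a flavone 3'-pinacolboronate and 8-iodo-tri-O-benzylapigenin. Benzyl ethers on all five phenols keep both methyl ethers distinct to the end.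

Key step: step 7

Assumption: the target structure carries no stereodescriptor, so the C3'–C8'' axis is treated as configurationally undefined and no control of axial chirality is attempted.

Locants: unprimed and singly primed locants belong to flavone unit 1 (the dimethoxy unit). Doubly and triply primed locants belong to flavone unit 2 (the apigenin unit).

Step 1
Reactants: 1 2,4,6-trihydroxyacetophenone
Product: 2 1-[2,4-bis(benzyloxy)-6-hydroxyphenyl]ethanone
Conditions: BnBr (2.1 equiv), K2CO3 (2.2 equiv), DMF, rt to 50 °C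
Reagents that add atoms: benzyl bromide, BrCc1ccccc1
Why: Williamson etherification alkylates the 4-OH and one of the two equivalent ortho OH groups, while the last OH stays hydrogen-bonded to the acetyl carbonyl and should not react with the limited amount of benzyl bromide.

Step 2
Reactants: 2 1-[2,4-bis(benzyloxy)-6-hydroxyphenyl]ethanone; 3 3-bromo-4,5-dimethoxybenzaldehyde (5-bromoveratraldehyde)
Product: 4 (E)-1-[2,4-bis(benzyloxy)-6-hydroxyphenyl]-3-(3-bromo-4,5-dimethoxyphenyl)prop-2-en-1-one
Conditions: KOH (50% aq.), EtOH/THF, rt, then dilute HCl work-up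
Reagents that add atoms: none
Why: In this Claisen–Schmidt condensation the acetophenone enolate adds to the non-enolisable aldehyde and E1cB loss of water should give the thermodynamically favoured (E)-enone, the aryl bromide and benzyl ethers being inert to aqueous KOH at room temperature.

Step 3
Reactants: 4 (E)-1-[2,4-bis(benzyloxy)-6-hydroxyphenyl]-3-(3-bromo-4,5-dimethoxyphenyl)prop-2-en-1-one
Product: 5 5,7-bis(benzyloxy)-2-(3-bromo-4,5-dimethoxyphenyl)-4H-chromen-4-one
Conditions: I2 (10 mol %), DMSO, 120 °C
Reagents that add atoms: none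
Why: This is the iodine-catalysed oxidative cyclisation of a 2'-hydroxychalcone (oxa-Michael closure to the flavanone, alpha-iodination, loss of HI, re-oxidation of HI to I2 by DMSO), run with a catalytic iodine load so that ring iodination and acid cleavage of the 5-O-benzyl ether should stay minor.

Step 4
Reactants: 5 5,7-bis(benzyloxy)-2-(3-bromo-4,5-dimethoxyphenyl)-4H-chromen-4-one
Product: 6 5,7-bis(benzyloxy)-2-[3,4-dimethoxy-5-(4,4,5,5-tetramethyl-1,3,2-dioxaborolan-2-yl)phenyl]-4H-chromen-4-one
Conditions: B2pin2 (1.2 equiv), Pd(dppf)Cl2 (5 mol %), KOAc (3 equiv), 1,4-dioxane, 90 °C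
Reagents that add atoms: bis(pinacolato)diboron, CC1(C)OB(OC1(C)C)B1OC(C)(C)C(C)(C)O1
Why: In this Miyaura borylation zerovalent palladium formed in situ inserts into the only C–Br bond, acetate-assisted transmetalation with B2pin2 and reductive elimination give the pinacol boronate, and the weak base KOAc should suppress homocoupling and leave the chromone untouched.

Step 5
Reactants: 7 apigenin
Product: 8 5,7-bis(benzyloxy)-2-[4-(benzyloxy)phenyl]-4H-chromen-4-one (tri-O-benzylapigenin)
Conditions: BnBr (4.5 equiv), K2CO3 (5 equiv), n-Bu4NI (cat.), DMF, 80 °C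
Reagents that add atoms: benzyl bromide, BrCc1ccccc1
Why: This is an exhaustive Williamson etherification in which excess benzyl bromide, iodide catalysis and heat force the chelated 5-OH to react after the more acidic 7-OH and 4'-OH.

Step 6
Reactants: 8 5,7-bis(benzyloxy)-2-[4-(benzyloxy)phenyl]-4H-chromen-4-one
Product: 9 5,7-bis(benzyloxy)-2-[4-(benzyloxy)phenyl]-8-iodo-4H-chromen-4-one
Conditions: NIS (1.1 equiv), DMF, 50 °C, dark
Reagents that add atoms: N-iodosuccinimide, O=C1CCC(=O)N1I
Why: In this electrophilic aromatic iodination ring A is the most electron-rich ring once the 5-oxygen is alkylated, and C8 (ortho to O1 and 7-OBn, para to 5-OBn, next to only one freely rotating benzyloxy group) should react before C6, which sits between two benzyloxy groups, in line with the known C8 preference of 5,7-dialkoxyflavones.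

Step 7
Reactants: 6 5,7-bis(benzyloxy)-2-[3,4-dimethoxy-5-(4,4,5,5-tetramethyl-1,3,2-dioxaborolan-2-yl)phenyl]-4H-chromen-4-one; 9 5,7-bis(benzyloxy)-2-[4-(benzyloxy)phenyl]-8-iodo-4H-chromen-4-one
Product: 10 5,7-bis(benzyloxy)-8-{5-[5,7-bis(benzyloxy)-4-oxo-4H-chromen-2-yl]-2,3-dimethoxyphenyl}-2-[4-(benzyloxy)phenyl]-4H-chromen-4-one (penta-O-benzyl-5'-methoxybilobetin)
Conditions: Pd(OAc)2 (5 mol %), SPhos (10 mol %), K3PO4 (3 equiv), degassed toluene/H2O 10:1, 100 °C
Reagents that add atoms: none
Why: Zerovalent palladium, formed in situ from Pd(OAc)2 and SPhos, inserts into the C8–I bond of 9, the phosphate-activated boronate 6 transfers its ring B carbon C3' to divalent palladium, and reductive elimination forges the C3'–C8'' bond. The closest known reaction type is the Suzuki–Miyaura coupling of di-ortho-oxygenated aryl iodides with ortho-methoxyarylboronates to tri-ortho-substituted biaryls, for which bulky electron-rich dialkylbiarylphosphines are the established ligands. No ring is closed and no stereocentre is set; the new axis, flanked by 4'-OMe, 7''-OBn and O1'', forms without configurational control, as the target demands none. Site selectivity is not left to the reaction, since boron and iodine mark the two carbons and 9 holds the only carbon–halogen bond in the flask. Boron sits on ring B of unit 1 and iodine on ring A of unit 2 because a boronate at C8'' between two oxygens would protodeboronate quickly, whereas an iodide there compensates for the slow oxidative addition of an electron-rich, hindered arene. Benzyl ethers, methyl ethers and both chromone carbonyls should be inert to the mild phosphate base.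

Step 8
Reactants: 10 penta-O-benzyl-5'-methoxybilobetin
Product: 11 5'-methoxybilobetin
Conditions: H2 (1 atm), 10% Pd/C, THF/MeOH 1:1, rt
Reagents that add atoms: none
Why: Catalytic hydrogenolysis cleaves the five benzylic C–O bonds, whereas the two aryl methyl ethers have no benzylic C–O bond and the chromone C2=C3 bonds are reduced far more slowly at one atmosphere and room temperature, so the target should be released in one operation.

Compound list
1 | 2,4,6-trihydroxyacetophenone (phloroacetophenone) | CC(=O)c1c(O)cc(O)cc1O | starting material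
2 | 1-[2,4-bis(benzyloxy)-6-hydroxyphenyl]ethanone | CC(=O)c1c(O)cc(OCc2ccccc2)cc1OCc1ccccc1 | intermediate
3 | 3-bromo-4,5-dimethoxybenzaldehyde (5-bromoveratraldehyde) | COc1cc(C=O)cc(Br)c1OC | starting material
4 | (E)-1-[2,4-bis(benzyloxy)-6-hydroxyphenyl]-3-(3-bromo-4,5-dimethoxyphenyl)prop-2-en-1-one | COc1cc(/C=C/C(=O)c2c(O)cc(OCc3ccccc3)cc2OCc2ccccc2)cc(Br)c1OC | intermediate
5 | 5,7-bis(benzyloxy)-2-(3-bromo-4,5-dimethoxyphenyl)-4H-chromen-4-one | COc1cc(-c2cc(=O)c3c(OCc4ccccc4)cc(OCc4ccccc4)cc3o2)cc(Br)c1OC | intermediate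
6 | 5,7-bis(benzyloxy)-2-[3,4-dimethoxy-5-(4,4,5,5-tetramethyl-1,3,2-dioxaborolan-2-yl)phenyl]-4H-chromen-4-one | COc1cc(-c2cc(=O)c3c(OCc4ccccc4)cc(OCc4ccccc4)cc3o2)cc(B2OC(C)(C)C(C)(C)O2)c1OC | intermediate
7 | apigenin, 5,7-dihydroxy-2-(4-hydroxyphenyl)-4H-chromen-4-one | O=c1cc(-c2ccc(O)cc2)oc2cc(O)cc(O)c12 | starting material
8 | 5,7-bis(benzyloxy)-2-[4-(benzyloxy)phenyl]-4H-chromen-4-one (tri-O-benzylapigenin) | O=c1cc(-c2ccc(OCc3ccccc3)cc2)oc2cc(OCc3ccccc3)cc(OCc3ccccc3)c12 | intermediate
9 | 5,7-bis(benzyloxy)-2-[4-(benzyloxy)phenyl]-8-iodo-4H-chromen-4-one | O=c1cc(-c2ccc(OCc3ccccc3)cc2)oc2c(I)c(OCc3ccccc3)cc(OCc3ccccc3)c12 | intermediate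
10 | penta-O-benzyl-5'-methoxybilobetin | COc1cc(-c2cc(=O)c3c(OCc4ccccc4)cc(OCc4ccccc4)cc3o2)cc(-c2c(OCc3ccccc3)cc(OCc3ccccc3)c3c(=O)cc(-c4ccc(OCc5ccccc5)cc4)oc23)c1OC | intermediate
11 | 5'-methoxybilobetin | COc1cc(-c2cc(=O)c3c(O)cc(O)cc3o2)cc(-c2c(O)cc(O)c3c(=O)cc(-c4ccc(O)cc4)oc23)c1OC | target

Total step count: 8
Longest linear sequence: 6 (steps 1, 2, 3, 4, 7, 8)

Steps most likely to fail

Risk 1 (step 7): oxidative addition and transmetalation at a carbon flanked by two ortho oxygens may be slow, and two large flavones may dissolve poorly. Protodeboronation and hydrodeiodination could then outrun the coupling. The fallback makes the same axis with a small partner and builds flavone unit 1 afterwards. It sets out from 3, 9 and 2 and comes back at 10.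
- Aldehyde 3 would be borylated (B2pin2, Pd(dppf)Cl2, KOAc, dioxane) to 3,4-dimethoxy-5-(4,4,5,5-tetramethyl-1,3,2-dioxaborolan-2-yl)benzaldehyde F1.
- This small, soluble boronate would be coupled with 9 under Suzuki–Miyaura conditions to 3-{5,7-bis(benzyloxy)-2-[4-(benzyloxy)phenyl]-4-oxo-4H-chromen-8-yl}-4,5-dimethoxybenzaldehyde F2.
- Claisen–Schmidt condensation of the aldehyde with acetophenone 2 (KOH, EtOH/THF, rt) would give the 8-aryl-flavone chalcone F3.
- Oxidative cyclisation with catalytic I2 in DMSO would close the second chromone and return to 10.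

Risk 2 (step 6): site selectivity of the iodination may be poor, with attack spreading to C6, C3 or the benzyloxyphenyl ring, or over-iodination may occur. The fallback fixes the iodine position before the chromone exists. It sets out from 2 and comes back at 9.
- Acetophenone 2 would be iodinated ortho to its free phenol (NIS, CH2Cl2, rt) to 1-[4,6-bis(benzyloxy)-2-hydroxy-3-iodophenyl]ethanone F4.
- Claisen–Schmidt condensation with commercial 4-benzyloxybenzaldehyde would give the (E)-3'-iodochalcone F5.
- Closure with catalytic I2 in DMSO must run through the only free OH, which lies next to the C–I carbon, so the iodine ends at C8 of 9.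

Risk 3 (step 3): HI at 120 °C may cleave the 5-O-benzyl group, and ring A may be iodinated as a side reaction. The fallback replaces the oxidative chalcone route by a redox-neutral Baker–Venkataraman sequence. It sets out from 2 and comes back at 5.
- Phenol 2 would be esterified with commercial 3-bromo-4,5-dimethoxybenzoic acid (EDC·HCl, DMAP, CH2Cl2) to 2-acetyl-3,5-bis(benzyloxy)phenyl 3-bromo-4,5-dimethoxybenzoate F6.
- KOH in pyridine at 50 °C would shift the aroyl group to carbon and give 1-[2,4-bis(benzyloxy)-6-hydroxyphenyl]-3-(3-bromo-4,5-dimethoxyphenyl)propane-1,3-dione F7.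
- Cyclodehydration with catalytic p-TsOH in toluene at 90 °C would give 5.

Further compounds
F1 | step 7 | 3,4-dimethoxy-5-(4,4,5,5-tetramethyl-1,3,2-dioxaborolan-2-yl)benzaldehyde | COc1cc(C=O)cc(B2OC(C)(C)C(C)(C)O2)c1OC
F2 | step 7 | 3-{5,7-bis(benzyloxy)-2-[4-(benzyloxy)phenyl]-4-oxo-4H-chromen-8-yl}-4,5-dimethoxybenzaldehyde | COc1cc(C=O)cc(-c2c(OCc3ccccc3)cc(OCc3ccccc3)c3c(=O)cc(-c4ccc(OCc5ccccc5)cc4)oc23)c1OC
F3 | step 7 | (E)-1-[2,4-bis(benzyloxy)-6-hydroxyphenyl]-3-(3-{5,7-bis(benzyloxy)-2-[4-(benzyloxy)phenyl]-4-oxo-4H-chromen-8-yl}-4,5-dimethoxyphenyl)prop-2-en-1-one | COc1cc(/C=C/C(=O)c2c(O)cc(OCc3ccccc3)cc2OCc2ccccc2)cc(-c2c(OCc3ccccc3)cc(OCc3ccccc3)c3c(=O)cc(-c4ccc(OCc5ccccc5)cc4)oc23)c1OC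
F4 | step 6 | 1-[4,6-bis(benzyloxy)-2-hydroxy-3-iodophenyl]ethanone | CC(=O)c1c(O)c(I)c(OCc2ccccc2)cc1OCc1ccccc1
F5 | step 6 | (E)-1-[4,6-bis(benzyloxy)-2-hydroxy-3-iodophenyl]-3-[4-(benzyloxy)phenyl]prop-2-en-1-one | O=C(/C=C/c1ccc(OCc2ccccc2)cc1)c1c(O)c(I)c(OCc2ccccc2)cc1OCc1ccccc1
F6 | step 3 | 2-acetyl-3,5-bis(benzyloxy)phenyl 3-bromo-4,5-dimethoxybenzoate | CC(=O)c1c(OC(=O)c2cc(Br)c(OC)c(OC)c2)cc(OCc2ccccc2)cc1OCc1ccccc1
F7 | step 3 | 1-[2,4-bis(benzyloxy)-6-hydroxyphenyl]-3-(3-bromo-4,5-dimethoxyphenyl)propane-1,3-dione | COc1cc(C(=O)CC(=O)c2c(O)cc(OCc3ccccc3)cc2OCc2ccccc2)cc(Br)c1OC
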